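**Assumptions.** Clerodane numbering is used for all bicyclic intermediates (ring A = C1–C4, C5, C10; ring B = C5–C10; C11–C12 chain on C9; C17 = 8‑Me; C18 on C4; C19 on C5; C20 = 9‑Me). α is the face of the C5 angular group and β the face of H‑10. Chiral catalysts, ligands and enzymes are not counted as starting materials. The ketoreductase is the (S)‑selective hit from a commercial screening panel. The route is a design proposal and has not been run.

## Retrosynthetic overview

1. Target ⇐ 4α,18‑spiro‑epoxide **37** (chloride opening last); butenolide ⇐ 3‑furyl group (¹O₂, then NaBH₄); esters ⇐ acetylation of the 6,19‑diol and acylation of the 1,12‑diol with (S)‑2‑methylbutanoic acid (from tiglic acid by Ru‑catalysed hydrogenation).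
2. C12 (S)‑carbinol ⇐ ketoreductase reduction of a 3‑furyl ketone (3‑furyllithium + C12 aldehyde); oxirane ⇐ C4 ketone (Corey–Chaykovsky).
3. 1β‑OH and H‑10β ⇐ hydroboration of a Δ1(10) alkene; 6α‑OH and 8α‑Me ⇐ Li/NH₃ reduction of a Δ7‑6‑one made by Saegusa, MeLi and oxidative 1,3‑transposition of the C8 ketone.
4. C9 quaternary centre ⇐ deconjugative allylation of a Wieland–Miescher‑type enone; C19 ⇐ angular allyl (isomerisation, cleavage).
5. Ring order: ring A (cyclohexane‑1,3‑dione) → ring B (amino‑acid‑catalysed Robinson/aldol annulation, first stereocentre) → oxirane → butenolide (from the furan).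

## Route

**Step 1**
Reactants: **1** cyclohexane‑1,3‑dione; **2** allyl bromide
Product: **3** 2‑allylcyclohexane‑1,3‑dione
Conditions: aq. KOH, Cu powder (cat.), rt
Reagents that add atoms: none beyond **2** (allyl bromide, C=CCBr)
Why: C‑allylation of the soft 1,3‑dione enolate by an allylic halide in water; no stereocentre.

**Step 2**
Reactants: **3**; **4** ethyl vinyl ketone
Product: **5** 2‑allyl‑2‑(3‑oxopentyl)cyclohexane‑1,3‑dione (prochiral triketone)
Conditions: Et₃N (cat.), EtOAc, rt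
Reagents that add atoms: none beyond **4** (CCC(=O)C=C)
Why: Michael addition of the acidic 2‑substituted dione to the enone gives the achiral triketone.

**Step 3**
Reactants: **5**
Product: **6** (S)‑8a‑allyl‑5‑methyl‑3,4,8,8a‑tetrahydronaphthalene‑1,6(2H,7H)‑dione (clerodane numbering: 5α‑allyl, 9‑Me, Δ9(10), 4,8‑dione)
Conditions: D‑phenylalanine (30 mol %), (1R)‑(−)‑CSA (15 mol %), DMF, 30→70 °C
Reagents that add atoms: none
Why: Hajos–Parrish–Eder–Sauer–Wiechert asymmetric aldol condensation; the enamine of the ethyl ketone attacks one enantiotopic ring carbonyl through the acid‑H‑bonded transition state, and the D‑amino acid gives the series opposite to L‑proline's (S)‑Wieland–Miescher ketone, i.e. angular allyl α.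

**Step 4**
Reactants: **6**
Product: **7** C4 mono‑1,3‑dioxolane of **6**
Conditions: ethylene glycol, TsOH (cat.), 4 Å MS, rt
Reagents that add atoms: ethylene glycol, OCCO
Why: The saturated ketone ketalises selectively over the conjugated enone carbonyl, as for the Wieland–Miescher ketone.

**Step 5**
Reactants: **7**
Product: **8** 5α‑(prop‑1‑enyl) isomer of **7** (E major; E/Z irrelevant)
Conditions: RuHCl(CO)(PPh₃)₃ (5 mol %), toluene, 80 °C
Reagents that add atoms: none
Why: Ru–H allyl‑to‑propenyl isomerisation under neutral conditions; the tetrasubstituted enone cannot migrate.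

**Step 6**
Reactants: **8**
Product: **9** 5α‑formyl compound (C19 aldehyde)
Conditions: OsO₄ (cat.), NaIO₄, 2,6‑lutidine, dioxane/H₂O, rt
Reagents that add atoms: osmium tetroxide, O=[Os](=O)(=O)=O; sodium periodate, [Na+].[O-]I(=O)(=O)=O
Why: Lemieux–Johnson cleavage of the isolated propenyl group; the electron‑poor tetrasubstituted enone is not dihydroxylated.

**Step 7**
Reactants: **9**
Product: **10** C19 primary alcohol (5α‑CH₂OH)
Conditions: NaBH₄, MeOH/CH₂Cl₂, −78 °C
Reagents that add atoms: none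
Why: Aldehyde‑selective hydride reduction at low temperature, which also outruns base‑induced deformylation of the angular aldehyde.

**Step 8**
Reactants: **10**
Product: **11** 19‑O‑benzyl ether
Conditions: 2‑benzyloxy‑1‑methylpyridinium triflate, MgO, PhCF₃, 85 °C
Reagents that add atoms: 2‑benzyloxy‑1‑methylpyridinium triflate, C[n+]1ccccc1OCc1ccccc1.[O-]S(=O)(=O)C(F)(F)F
Why: Neutral (Dudley) benzylation avoids the alkoxide that would trigger vinylogous retro‑aldol loss of formaldehyde.

**Step 9**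
Reactants: **11**; **2** allyl bromide
Product: **12** 9β‑allyl‑9α‑methyl‑19‑benzyloxy‑4,4‑ethylenedioxy‑Δ1(10)‑octalin‑8‑one
Conditions: KOt‑Bu, t‑BuOH/THF, 0 °C; then **2**, rt
Reagents that add atoms: none beyond **2**
Why: Deconjugative α‑alkylation of the thermodynamic extended dienolate; the allyl group enters C9 anti to the axial 5α‑CH₂OBn (avoiding a 1,3‑diaxial clash), giving 9β‑CH₂R/9α‑Me and moving the alkene to Δ1(10).

**Step 10**
Reactants: **12**
Product: **13** 9β‑(2‑oxoethyl) compound (C12 aldehyde)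
Conditions: OsO₄ (cat.), NaIO₄, 2,6‑lutidine, dioxane/H₂O, rt
Reagents that add atoms: osmium tetroxide, O=[Os](=O)(=O)=O; sodium periodate, [Na+].[O-]I(=O)(=O)=O
Why: Lemieux–Johnson cleavage of the terminal alkene; the Δ1(10) alkene, flanked by two quaternary carbons, is too hindered for OsO₄.

**Step 11**
Reactants: **13**
Product: **14** C12 primary alcohol
Conditions: NaBH₄, MeOH, −78→−40 °C
Reagents that add atoms: none
Why: Chemoselective reduction of the aldehyde over the neopentyl C8 ketone.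

**Step 12**
Reactants: **14**
Product: **15** 12‑O‑TBS ether
Conditions: TBSCl, imidazole, DMF, rt
Reagents that add atoms: TBSCl, CC(C)(C)[Si](C)(C)Cl
Why: Standard silylation of the primary alcohol.

**Step 13**
Reactants: **15**
Product: **16** Δ1(10),6‑dien‑8‑one
Conditions: LDA, TMSCl, THF, −78 °C; then Pd(OAc)₂, MeCN, rt
Reagents that add atoms: none
Why: Saegusa–Ito dehydrogenation; C9 is quaternary, so enolisation can only occur toward C7.

**Step 14**
Reactants: **16**
Product: **17** 8‑hydroxy‑8‑methyl‑Δ1(10),6‑diene (C8 epimers, irrelevant)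
Conditions: MeLi, CeCl₃, THF, −78 °C
Reagents that add atoms: methyllithium, [Li]C
Why: Organocerium 1,2‑addition to the non‑enolisable hindered enone installs C17.

**Step 15**
Reactants: **17**
Product: **18** 8‑methyl‑Δ1(10),7‑dien‑6‑one
Conditions: PCC, 4 Å MS, CH₂Cl₂, rt
Reagents that add atoms: pyridinium chlorochromate, [O-][Cr](=O)(=O)Cl.c1cc[nH+]cc1
Why: Babler–Dauben oxidative 1,3‑transposition ([3,3] shift of the tertiary allylic chromate) moves oxygen to C6 and leaves C7=C8(Me).

**Step 16**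
Reactants: **18**
Product: **19** 6α,19‑diol with 8α‑Me (8β‑H), Δ1(10), 4‑ketal, 12‑OTBS
Conditions: Li, NH₃(l)/THF, t‑BuOH, −78→−33 °C; then MeOH; NH₄Cl
Reagents that add atoms: none
Why: Dissolving‑metal reduction. Ring A locks ring B so that C19 and C20 are pseudo‑axial on the α face, so C8 is protonated axially from β (8α‑Me). The C6 ketone gives the thermodynamic equatorial 6α‑OH, and the benzyl ether is cleaved in the same operation.

**Step 17**
Reactants: **19**
Product: **20** 6α,19‑O‑di‑tert‑butylsilylene derivative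
Conditions: t‑Bu₂Si(OTf)₂, 2,6‑lutidine, CH₂Cl₂, 0 °C
Reagents that add atoms: di‑tert‑butylsilyl bis(triflate), CC(C)(C)[Si](OS(=O)(=O)C(F)(F)F)(OS(=O)(=O)C(F)(F)F)C(C)(C)C
Why: The gauche 1,3‑diol (equatorial 6α‑O, axial C19) closes to a six‑membered silylene stable to base and mild acid.

**Step 18**
Reactants: **20**
Product: **21** 1β‑alcohol, 10β‑H (trans‑decalin)
Conditions: BH₃·THF, THF, 0→45 °C; then NaOH, H₂O₂, 0 °C
Reagents that add atoms: hydrogen peroxide, OO (boron from B.C1CCOC1 is not retained)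
Why: Hydroboration–oxidation; the α face is blocked by axial C19 and C20, so syn addition from β gives H‑10β and the equatorial 1β‑OH (same sense as 4,4‑dimethyl‑Δ5‑steroids).

**Step 19**
Reactants: **21**
Product: **22** 1β‑O‑PMB ether
Conditions: NaH, PMBCl, TBAI, DMF, 0 °C→rt
Reagents that add atoms: 4‑methoxybenzyl chloride, COc1ccc(CCl)cc1
Why: Williamson etherification gives a C1 protecting group orthogonal to silyl groups and esters.

**Step 20**
Reactants: **22**
Product: **23** 4‑ketone, 12‑ol (PMB and silylene retained)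
Conditions: PPTS, acetone/H₂O, 60 °C
Reagents that add atoms: water, O
Why: Mild acid hydrolysis removes the dioxolane and the primary TBS ether together; PMB and the six‑membered silylene are stable at this pH.

**Step 21**
Reactants: **23**
Product: **24** 4α,18‑epoxide (spiro‑oxirane, O α/equatorial, CH₂ β/axial), 12‑ol
Conditions: Me₃S⁺ I⁻, KHMDS, THF, −10 °C→rt
Reagents that add atoms: trimethylsulfonium iodide, C[S+](C)C.[I-]
Why: Corey–Chaykovsky epoxidation; the irreversible sulfonium ylide attacks axially from the open β face (the equatorial path is blocked by C19‑O and the silylene), giving the natural epoxide configuration. With C6‑O and C19‑O silylated, no retro‑aldol is possible.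

**Step 22**
Reactants: **24**
Product: **25** C12 aldehyde
Conditions: Dess–Martin periodinane, NaHCO₃, CH₂Cl₂, rt
Reagents that add atoms: none
Why: Buffered DMP oxidation of the primary alcohol; the epoxide and PMB ether are inert.

**Step 23**
Reactants: **25**; **26** 3‑bromofuran
Product: **27** 12‑(furan‑3‑yl)‑12‑ol (C12 epimers)
Conditions: **26**, n‑BuLi, THF, −78 °C; then **25**, −78 °C
Reagents that add atoms: none beyond **26** (Brc1ccoc1)
Why: Br/Li exchange at −78 °C gives 3‑furyllithium, which adds to the aldehyde far faster than to the hindered epoxide; no esters are present.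

**Step 24**
Reactants: **27**
Product: **28** 3‑furyl ketone (12‑one)
Conditions: Dess–Martin periodinane, NaHCO₃, CH₂Cl₂, rt
Reagents that add atoms: none
Why: Oxidation converges the C12 epimers to one ketone and deactivates the furan for the next steps.

**Step 25**
Reactants: **28**
Product: **29** 6α,19‑diol
Conditions: TBAF, AcOH, THF, rt
Reagents that add atoms: none
Why: Buffered fluoride removes the silylene while no esters are present; the hindered epoxide is stable to fluoride.

**Step 26**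
Reactants: **29**
Product: **30** 6α,19‑diacetate
Conditions: Ac₂O, pyridine, DMAP, CH₂Cl₂, rt
Reagents that add atoms: acetic anhydride, CC(=O)OC(C)=O
Why: Acylation of the only two free hydroxyls (C1 is still a PMB ether).

**Step 27**
Reactants: **30**
Product: **31** 1β‑ol
Conditions: DDQ, CH₂Cl₂/pH 7 buffer, 0 °C
Reagents that add atoms: none
Why: Oxidative PMB cleavage; the acylfuran is electron‑poor and tolerates DDQ, and the acetates and epoxide are untouched.

**Step 28**
Reactants: **31**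
Product: **32** (12S)‑1β,12‑diol
Conditions: ketoreductase (KRED, (S)‑selective), NADP⁺, glucose dehydrogenase/glucose, KPi buffer pH 7.0, 10 % DMSO, 30 °C
Reagents that add atoms: none
Why: Enzymatic (ketoreductase) reduction of the heteroaryl ketone; hydride from NADPH is delivered to one face under active‑site control, setting C12 (S) independently of the remote decalin stereocentres, at neutral pH that spares the acetates and epoxide.

**Step 29**
Reactants: **33** tiglic acid
Product: **34** (S)‑2‑methylbutanoic acid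
Conditions: H₂ (4 atm), Ru(OAc)₂[(S)‑H₈‑BINAP] (0.5 mol %), MeOH, rt
Reagents that add atoms: none
Why: Noyori‑type carboxylate‑directed asymmetric hydrogenation; the (S)‑ligand gives the (S)‑acid.

**Step 30**
Reactants: **32**; **34**
Product: **35** 1β,12S‑bis[(S)‑2‑methylbutanoate] (furan, epoxide, 6,19‑diacetate)
Conditions: **34** (5 equiv), DIC, DMAP, CH₂Cl₂, 0 °C→rt
Reagents that add atoms: none beyond **34** (CC[C@H](C)C(=O)O)
Why: Steglich esterification of both secondary alcohols; the simple α‑alkyl acid does not epimerise, and C12 is acylated with retention.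

**Step 31**
Reactants: **35**
Product: **36** γ‑hydroxybutenolide (4‑substituted 5‑hydroxyfuran‑2(5H)‑one; C16 epimers)
Conditions: O₂, hν, rose bengal, i‑Pr₂NEt, CH₂Cl₂/MeOH, −78 °C
Reagents that add atoms: oxygen, O=O
Why: Singlet‑oxygen [4+2] addition to the furan, then hindered‑base fragmentation by removal of the distal, less hindered endoperoxide proton, puts the carbonyl away from the side chain.

**Step 32**
Reactants: **36**
Product: **37** 4α,18‑epoxy butenolide (4‑substituted furan‑2(5H)‑one)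
Conditions: NaBH₄, EtOH, 0 °C; then pH 4 buffer
Reagents that add atoms: none
Why: Borohydride reduces the masked aldehyde of the hydroxybutenolide and the (Z)‑hydroxy acid relactonises to the β‑substituted butenolide; C12 is already acylated, so only C16‑OH can close.

**Step 33**
Reactants: **37**
Product: **38** ajugaciliatin A
Conditions: LiCl, AcOH, THF, rt
Reagents that add atoms: lithium chloride, [Li+].[Cl-]
Why: Mildly acidic SN2 opening of the spiro‑epoxide by chloride at the primary C18; the C4–O bond is untouched, so the 4α‑OH configuration is retained.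

## Compound list

1 | cyclohexane‑1,3‑dione | O=C1CCCC(=O)C1 | starting material
2 | allyl bromide | C=CCBr | starting material
3 | 2‑allylcyclohexane‑1,3‑dione | C=CCC1C(=O)CCCC1=O | intermediate
4 | ethyl vinyl ketone | CCC(=O)C=C | starting material
5 | 2‑allyl‑2‑(3‑oxopentyl)cyclohexane‑1,3‑dione | CCC(=O)CCC1(CC=C)C(=O)CCCC1=O | intermediate
6 | (S)‑8a‑allyl‑5‑methyl enedione (5α‑allyl) | CC1=C2CCCC(=O)[C@]2(CC=C)CCC1=O | intermediate
7 | C4 dioxolane of 6 | CC1=C2CCCC3(OCCO3)[C@]2(CC=C)CCC1=O | intermediate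
8 | 5α‑propenyl ketal enone | CC1=C2CCCC3(OCCO3)[C@]2(/C=C/C)CCC1=O | intermediate
9 | 5α‑formyl ketal enone | CC1=C2CCCC3(OCCO3)[C@]2(C=O)CCC1=O | intermediate
10 | 19‑hydroxy ketal enone | CC1=C2CCCC3(OCCO3)[C@]2(CO)CCC1=O | intermediate
11 | 19‑O‑benzyl ketal enone | CC1=C2CCCC3(OCCO3)[C@]2(COCc4ccccc4)CCC1=O | intermediate
12 | 9β‑allyl‑9α‑methyl‑Δ1(10)‑8‑one | C=CC[C@@]1(C)C(=O)CC[C@]2(COCc3ccccc3)C1=CCCC24OCCO4 | intermediate
13 | C12 aldehyde | O=CC[C@@]1(C)C(=O)CC[C@]2(COCc3ccccc3)C1=CCCC24OCCO4 | intermediate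
14 | C12 alcohol | OCC[C@@]1(C)C(=O)CC[C@]2(COCc3ccccc3)C1=CCCC24OCCO4 | intermediate
15 | 12‑OTBS 8‑ketone | CC(C)(C)[Si](C)(C)OCC[C@@]1(C)C(=O)CC[C@]2(COCc3ccccc3)C1=CCCC24OCCO4 | intermediate
16 | Δ1(10),6‑dien‑8‑one | CC(C)(C)[Si](C)(C)OCC[C@@]1(C)C(=O)C=C[C@]2(COCc3ccccc3)C1=CCCC24OCCO4 | intermediate
17 | 8‑hydroxy‑8‑methyl‑Δ1(10),6‑diene | CC(C)(C)[Si](C)(C)OCC[C@@]1(C)C(C)(O)C=C[C@]2(COCc3ccccc3)C1=CCCC24OCCO4 | intermediate
18 | 8‑methyl‑Δ1(10),7‑dien‑6‑one | CC(C)(C)[Si](C)(C)OCC[C@@]1(C)C(C)=CC(=O)[C@]2(COCc3ccccc3)C1=CCCC24OCCO4 | intermediate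
19 | 6α,19‑diol, 8α‑Me, Δ1(10) | CC(C)(C)[Si](C)(C)OCC[C@@]1(C)[C@H](C)C[C@H](O)[C@]2(CO)C1=CCCC24OCCO4 | intermediate
20 | 6α,19‑O‑di‑tert‑butylsilylene | CC(C)(C)[Si](C)(C)OCC[C@@]1(C)[C@H](C)C[C@H](O[Si](C(C)(C)C)(C(C)(C)C)OC5)[C@]25C1=CCCC24OCCO4 | intermediate
21 | 1β‑ol, 10β‑H | CC(C)(C)[Si](C)(C)OCC[C@@]1(C)[C@H](C)C[C@H](O[Si](C(C)(C)C)(C(C)(C)C)OC5)[C@]25[C@@H]1[C@H](O)CCC24OCCO4 | intermediate
22 | 1β‑OPMB | CC(C)(C)[Si](C)(C)OCC[C@@]1(C)[C@H](C)C[C@H](O[Si](C(C)(C)C)(C(C)(C)C)OC5)[C@]25[C@@H]1[C@H](OCc6ccc(OC)cc6)CCC24OCCO4 | intermediate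
23 | 4‑ketone, 12‑ol | OCC[C@@]1(C)[C@H](C)C[C@H](O[Si](C(C)(C)C)(C(C)(C)C)OC5)[C@]25[C@@H]1[C@H](OCc6ccc(OC)cc6)CCC2=O | intermediate
24 | 4α,18‑epoxide, 12‑ol | OCC[C@@]1(C)[C@H](C)C[C@H](O[Si](C(C)(C)C)(C(C)(C)C)OC5)[C@]25[C@@H]1[C@H](OCc6ccc(OC)cc6)CC[C@]2(O3)C3 | intermediate
25 | epoxide, 12‑al | O=CC[C@@]1(C)[C@H](C)C[C@H](O[Si](C(C)(C)C)(C(C)(C)C)OC5)[C@]25[C@@H]1[C@H](OCc6ccc(OC)cc6)CC[C@]2(O3)C3 | intermediate
26 | 3‑bromofuran | Brc1ccoc1 | starting material
27 | 12‑(3‑furyl) carbinol (C12 epimers) | OC(C[C@@]1(C)[C@H](C)C[C@H](O[Si](C(C)(C)C)(C(C)(C)C)OC5)[C@]25[C@@H]1[C@H](OCc6ccc(OC)cc6)CC[C@]2(O3)C3)c1ccoc1 | intermediate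
28 | 3‑furyl ketone | O=C(C[C@@]1(C)[C@H](C)C[C@H](O[Si](C(C)(C)C)(C(C)(C)C)OC5)[C@]25[C@@H]1[C@H](OCc6ccc(OC)cc6)CC[C@]2(O3)C3)c1ccoc1 | intermediate
29 | furyl ketone 6α,19‑diol | O=C(C[C@@]1(C)[C@H](C)C[C@H](O)[C@]2(CO)[C@@H]1[C@H](OCc6ccc(OC)cc6)CC[C@]2(O3)C3)c1ccoc1 | intermediate
30 | 6α,19‑diacetate, 1β‑OPMB | O=C(C[C@@]1(C)[C@H](C)C[C@H](OC(C)=O)[C@]2(COC(C)=O)[C@@H]1[C@H](OCc6ccc(OC)cc6)CC[C@]2(O3)C3)c1ccoc1 | intermediate
31 | 1β‑ol furyl ketone diacetate | O=C(C[C@@]1(C)[C@H](C)C[C@H](OC(C)=O)[C@]2(COC(C)=O)[C@@H]1[C@H](O)CC[C@]2(O3)C3)c1ccoc1 | intermediate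
32 | (12S)‑1β,12‑diol | O[C@@H](C[C@@]1(C)[C@H](C)C[C@H](OC(C)=O)[C@]2(COC(C)=O)[C@@H]1[C@H](O)CC[C@]2(O3)C3)c1ccoc1 | intermediate
33 | tiglic acid | C/C=C(\C)C(=O)O | starting material
34 | (S)‑2‑methylbutanoic acid | CC[C@H](C)C(=O)O | intermediate
35 | 1,12‑bis[(S)‑2‑methylbutanoate] furan epoxide | CC[C@H](C)C(=O)O[C@@H](C[C@@]1(C)[C@H](C)C[C@H](OC(C)=O)[C@]2(COC(C)=O)[C@@H]1[C@H](OC(=O)[C@@H](C)CC)CC[C@]2(O3)C3)c1ccoc1 | intermediate
36 | γ‑hydroxybutenolide (C16 epimers) | CC[C@H](C)C(=O)O[C@@H](C[C@@]1(C)[C@H](C)C[C@H](OC(C)=O)[C@]2(COC(C)=O)[C@@H]1[C@H](OC(=O)[C@@H](C)CC)CC[C@]2(O3)C3)C1=CC(=O)OC1O | intermediate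
37 | 4α,18‑epoxy butenolide | CC[C@H](C)C(=O)O[C@@H](C[C@@]1(C)[C@H](C)C[C@H](OC(C)=O)[C@]2(COC(C)=O)[C@@H]1[C@H](OC(=O)[C@@H](C)CC)CC[C@]2(O3)C3)C1=CC(=O)OC1 | intermediate
38 | ajugaciliatin A | CC[C@H](C)C(=O)O[C@@H](C[C@@]1(C)[C@H](C)C[C@H](OC(C)=O)[C@]2(COC(C)=O)[C@@H]1[C@H](OC(=O)[C@@H](C)CC)CC[C@]2(O)CCl)C1=CC(=O)OC1 | target

## Summary

Total steps: 33. Longest linear sequence: 32 (steps 1–28 and 30–33, from cyclohexane‑1,3‑dione); step 29 is a one‑step side branch.

Steps most likely to fail: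

1. **Step 18, hydroboration of the Δ1(10) alkene flanked by two quaternary carbons** (may be too slow). Fallback: epoxidise from the β face with DMDO, rearrange to the 1‑ketone with BF₃·OEt₂ (Meinwald), equilibrate C10 to the trans‑fused ketone, then reduce with dissolving metal to the equatorial 1β‑alcohol.
2. **Step 21, Corey–Chaykovsky on the hindered C4 ketone** (enolisation or poor face selectivity). Fallback: Tebbe/Wittig methylenation to the 4(18)‑exocyclic alkene, then NBS/H₂O bromohydrin formation (Br⁺ on the open β face, water anti at C4) and base closure to the same 4α,18‑epoxide.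
3. **Step 28, ketoreductase acceptance of the bulky furyl ketone.** Fallback: oxazaborolidine‑catalysed (CBS) borane reduction of ketone **28** or **31**; if selectivity is still poor, separate the C12 epimers and recycle the wrong one by Mitsunobu inversion or re‑oxidation.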